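A direct plan would couple a C12 bromo acid with an isopentenyl Grignard reagent, make the ynone through a Weinreb amide and reduce it by asymmetric transfer hydrogenation to the propargylic alcohol A1.
A1 would then be turned by hydroxyl-directed vinylmagnesiation, CO2 capture and lactonisation into the 4-vinylbutenolide A2; ozonolysis (to the keto aldehyde A3) and chlorite oxidation would unveil ketone and acid.
Weakest would be the directed anti-carbomagnesiation/carboxylation of A1: regiochemistry and alkene geometry would hang on one magnesium chelate, vinyl Grignard reagents add sluggishly, and every failure would be paid in enantioenriched material.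
Next would be the double ozonolysis of A2: ozone would have to cleave a remote alkene and the vinyl group of a dienoate but spare the tetrasubstituted ring alkene, on the most precious material of the route.
Third would be the oxidation-state detour as a whole: ketone and carboxyl would travel as alkenes, so that three chain-building steps and two oxidations would add almost no complexity.

Plan of the new route
Ring numbering: O1, C2(=O), C3(Me), C4(CO2H), C5(H, chain). The array O1–C5–C4=C3–C2(=O) is the cyclised form of a 2,3-allenoate C5=C4=C3–C2O2Me, in which C5 (allene terminus) takes up the oxygen and C4 (central carbon) an electrophile.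
The retrosynthesis cuts C4–CO2H (carbonylation of C4–I), then O1–C5 together with C4–I (iodolactonisation of the allenoate), then C3–C2 (carbonylation of a racemic propargylic carbonate), then C4–C5 and C(=O)–CH3 (two Grignard reagents on an aldehyde–Weinreb amide from 15-pentadecanolide).
The only ring arises in the penultimate step, by alkyl–oxygen closure at C5. Its stereocentre is relayed from an allene axis that a chiral palladium catalyst sets enantioconvergently from the racemate; the propargylic C5–O bond is made only to be broken.
No carbometalation and no ozonolysis occur, and no carbonyl group is carried in masked form: the ketone carbon is the lactone carbon of the starting material and the carboxyl carbon is CO.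

Key step: step 6

The enantiomer of DTBM-SEGPHOS (the bisphosphine 5,5′-bis[bis(3,5-di-tert-butyl-4-methoxyphenyl)phosphino]-4,4′-bi-1,3-benzodioxole) that gives the (S)-allene axis is used in step 5; the first run settles the choice.

Step 1
Reactants: 1 ω-pentadecalactone (oxacyclohexadecan-2-one)
Product: 3 15-hydroxy-N-methoxy-N-methylpentadecanamide, via chloromagnesium alkoxide 2 (not isolated)
Conditions: MeNH(OMe)·HCl (2.0 equiv), i-PrMgCl (4.0 equiv), THF, −20 → 0 °C; then 1 M HCl, 0 °C
Reagents that add atoms: N,O-dimethylhydroxylamine hydrochloride, CNOC.Cl
Why: Ring-opening aminolysis of the macrolactone by the chloromagnesium amide of N,O-dimethylhydroxylamine (Weinreb amide formation) is driven by the magnesium alkoxide that forms and delivers the whole C15 chain with its two ends already differentiated.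

Step 2
Reactants: 3 15-hydroxy-N-methoxy-N-methylpentadecanamide
Product: 4 N-methoxy-N-methyl-15-oxopentadecanamide
Conditions: TEMPO (10 mol %), PhI(OAc)2 (1.2 equiv), CH2Cl2, rt
Reagents that add atoms: none
Why: Oxoammonium-mediated (TEMPO) oxidation with PhI(OAc)2 as the terminal oxidant stops at the aldehyde in the absence of water and does not touch the Weinreb amide.

Step 3
Reactants: 4 N-methoxy-N-methyl-15-oxopentadecanamide; 5 prop-1-ynylmagnesium bromide; 6 methylmagnesium bromide
Product: 9 rac-16-hydroxynonadec-17-yn-2-one, via alkoxide amide 7 (not isolated), via tetrahedral adduct 8 (not isolated)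
Conditions: 5 (0.5 M in THF, 1.1 equiv), THF, −78 °C; then 6 (3 M in Et2O, 2.5 equiv), −78 → 0 °C; 1 M HCl, 0 °C
Reagents that add atoms: none
Why: Two Grignard additions in one flask: at −78 °C the alkynyl reagent adds to the aldehyde much faster than to the Weinreb amide, which then takes up exactly one methyl group because its magnesium chelate survives until the acid quench (Weinreb ketone synthesis), so the ketone never meets a Grignard reagent; the carbinol centre is left racemic on purpose.

Step 4
Reactants: 9 rac-16-hydroxynonadec-17-yn-2-one
Product: 10 rac-methyl 18-oxononadec-2-yn-4-yl carbonate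
Conditions: ClCO2Me (1.5 equiv), pyridine (3 equiv), DMAP (5 mol %), CH2Cl2, 0 °C → rt
Reagents that add atoms: methyl chloroformate, COC(=O)Cl
Why: Acylation of the secondary alcohol with methyl chloroformate and pyridine (DMAP catalysis) installs the carbonate that zerovalent palladium ionises under neutral conditions; the methyl ketone and the alkyne are inert.

Step 5
Reactants: 10 rac-methyl 18-oxononadec-2-yn-4-yl carbonate; 11 carbon monoxide
Product: 12 methyl (S)-2-methyl-18-oxononadeca-2,3-dienoate (axial chirality)
Conditions: [PdCl(η3-PhCHCHCH2)]2 (2 mol %), DTBM-SEGPHOS (6 mol %, as the single enantiomer that gives 12), CO (1 atm), MeOH–toluene, rt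
Reagents that add atoms: methanol, CO
Why: Enantioconvergent palladium-catalysed carbonylation of a racemic propargylic carbonate (dynamic kinetic asymmetric transformation): anti-SN2′ oxidative addition with loss of CO2 gives allenylpalladium methoxide species that interconvert faster than CO inserts, the chiral bisphosphine lets one of them insert CO preferentially, and methanolysis of the acylpalladium releases the allenoate, whose (S) axis is thus set by the ligand and not by the configuration of 10.

Step 6
Reactants: 12 methyl (S)-2-methyl-18-oxononadeca-2,3-dienoate
Product: 14 (S)-4-iodo-3-methyl-5-(14-oxopentadecyl)furan-2(5H)-one, via 2-methoxyfuranylium iodide 13 (not isolated)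
Conditions: I2 (2.0 equiv), MeCN–H2O (15:1), rt, dark; aq Na2S2O3
Reagents that add atoms: iodine, II
Why: Iodine activates the distal C4=C5 π-bond of the allenoate (ring numbering), whose p-orbitals lie in the plane of the ester; the ester carbonyl oxygen attacks C5 anti to iodine, and iodide demethylates the 2-methoxyfuranylium ion 13 to the lactone (iodolactonisation of 2,3-allenoates to 4-iodobutenolides is the closest known reaction type). The ring closes through O1–C5 by 5-endo-trig attack on the allene terminus, which is feasible here because the attacked π-bond is orthogonal to the conjugated one and points at the carbonyl oxygen. The new stereocentre C5 is controlled by the allene axis alone: H and the chain at the allene terminus stand above and below the plane in which the ring forms and keep their places, so the (S) axis gives (S)-C5 whichever face iodine takes. The step needs attack on C4=C5 and not on the ester-conjugated C3=C4 bond, which the electron-poor character of the latter secures. It also needs ring closure faster than opening of the iodonium ion to a rotatable 2-iodoallyl cation, which the intramolecular nucleophile and the polar aqueous medium secure. Iodine ends on C4, exactly where the carboxyl group is needed, and the methyl ketone is not enolised in this neutral to acidic medium.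

Step 7
Reactants: 14 (S)-4-iodo-3-methyl-5-(14-oxopentadecyl)furan-2(5H)-one; 11 carbon monoxide
Product: 16 (S)-4-methyl-5-oxo-2-(14-oxopentadecyl)-2,5-dihydrofuran-3-carboxylic acid, via potassium carboxylate 15 (not isolated)
Conditions: PdCl2(PPh3)2 (5 mol %), CO (1 atm), KOAc (3 equiv), DMF–H2O (9:1), 40 °C; then 1 M HCl, 0 °C
Reagents that add atoms: water, O
Why: Palladium-catalysed hydroxycarbonylation of an alkenyl iodide (oxidative addition of zerovalent palladium into C4–I, CO insertion, capture of the acylpalladium by acetate and water) puts the carboxyl group on C4 at its final oxidation level, the weak base acetate should not deprotonate C5, and syn-β-oxygen elimination is impossible because Pd–C4 and C5–O1 are anti-coplanar in the ring.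

Compound list
1 | ω-pentadecalactone (oxacyclohexadecan-2-one) | O=C1CCCCCCCCCCCCCCO1 | starting material
2 | chloromagnesium alkoxide of 15-hydroxy-N-methoxy-N-methylpentadecanamide | CON(C)C(=O)CCCCCCCCCCCCCCO[Mg]Cl | intermediate
3 | 15-hydroxy-N-methoxy-N-methylpentadecanamide | CON(C)C(=O)CCCCCCCCCCCCCCO | intermediate
4 | N-methoxy-N-methyl-15-oxopentadecanamide | CON(C)C(=O)CCCCCCCCCCCCCC=O | intermediate
5 | prop-1-ynylmagnesium bromide | CC#C[Mg]Br | starting material
6 | methylmagnesium bromide | C[Mg]Br | starting material
7 | bromomagnesium alkoxide of rac-15-hydroxy-N-methoxy-N-methyloctadec-16-ynamide (alkoxide amide) | CON(C)C(=O)CCCCCCCCCCCCCC(O[Mg]Br)C#CC | intermediate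
8 | bis(bromomagnesium) salt of the methyl adduct of 7 at the amide carbon (tetrahedral adduct, mixture of diastereomers) | CON(C)C(C)(O[Mg]Br)CCCCCCCCCCCCCC(O[Mg]Br)C#CC | intermediate
9 | rac-16-hydroxynonadec-17-yn-2-one | CC(=O)CCCCCCCCCCCCCC(O)C#CC | intermediate
10 | rac-methyl 18-oxononadec-2-yn-4-yl carbonate | CC(=O)CCCCCCCCCCCCCC(OC(=O)OC)C#CC | intermediate
11 | carbon monoxide | [C-]#[O+] | starting material
12 | methyl (S)-2-methyl-18-oxononadeca-2,3-dienoate (axial chirality) | CC(=O)CCCCCCCCCCCCCC=[C@@]=C(C)C(=O)OC | intermediate
13 | (S)-3-iodo-5-methoxy-4-methyl-2-(14-oxopentadecyl)-2H-furan-1-ium iodide | CC(=O)CCCCCCCCCCCCC[C@@H]1[O+]=C(OC)C(C)=C1I.[I-] | intermediate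
14 | (S)-4-iodo-3-methyl-5-(14-oxopentadecyl)furan-2(5H)-one | CC(=O)CCCCCCCCCCCCC[C@@H]1OC(=O)C(C)=C1I | intermediate
15 | potassium (S)-4-methyl-5-oxo-2-(14-oxopentadecyl)-2,5-dihydrofuran-3-carboxylate | CC(=O)CCCCCCCCCCCCC[C@@H]1OC(=O)C(C)=C1C(=O)[O-].[K+] | intermediate
16 | (S)-4-methyl-5-oxo-2-(14-oxopentadecyl)-2,5-dihydrofuran-3-carboxylic acid | CC(=O)CCCCCCCCCCCCC[C@@H]1OC(=O)C(C)=C1C(=O)O | target

Total step count: 7. Longest linear sequence: 7 steps.

Steps most likely to fail

Step 5. The allenylpalladium intermediates may not interconvert fast enough relative to CO insertion, so that enantiocontrol stays incomplete, or the allenoate may isomerise to the conjugated 2,4-dienoate. The fallback sets out from 9 and returns at 12, and replaces the enantioconvergent step by a catalyst-controlled reduction followed by a stereospecific substitution. Oxidation of 9 with Dess–Martin periodinane would give nonadec-17-yne-2,16-dione F1. Noyori transfer hydrogenation with RuCl[(R,R)-TsDPEN](p-cymene) in i-PrOH, which should reduce the ynone far faster than the methyl ketone, would give (R)-16-hydroxynonadec-17-yn-2-one F2. Mesylation (MsCl, Et3N, CH2Cl2, −20 °C) would give (R)-18-oxononadec-2-yn-4-yl methanesulfonate F3. Carbonylation with the achiral catalyst Pd(PPh3)4 (CO, MeOH, THF, rt) would then give 12, because anti-SN2′ oxidative addition and CO insertion with retention turn the (R) centre into the (S) axis.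

Step 6. Axial chirality may leak away through reversible opening of the iodonium ion before the weakly nucleophilic ester oxygen closes the ring. The fallback sets out from 12 and returns at 14, and changes the cyclising species from the neutral ester to the free acid. Saponification (LiOH, THF–H2O, 0 °C) would give (S)-2-methyl-18-oxononadeca-2,3-dienoic acid F4. Iodolactonisation of F4 with N-iodosuccinimide (CH2Cl2, 0 °C) would give 14; the carboxyl oxygen should capture the iodonium ion faster, and no demethylation is needed.

Step 7. Partial epimerisation at C5, hydrolytic opening of the lactone in the warm aqueous medium, or reductive loss of iodine may occur. The fallback sets out from 14 and returns at 16, and avoids water and any basic aqueous phase. Carbonylation with 4-methoxybenzyl alcohol (PdCl2(PPh3)2, CO, i-Pr2NEt, toluene, 50 °C) would give 4-methoxybenzyl (S)-4-methyl-5-oxo-2-(14-oxopentadecyl)-2,5-dihydrofuran-3-carboxylate F5. Acidic cleavage (CF3CO2H, Et3SiH, CH2Cl2, 0 °C) would then liberate 16 under conditions in which C5 cannot be deprotonated.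

Further compounds
F1 | step 5 | nonadec-17-yne-2,16-dione | CC(=O)CCCCCCCCCCCCCC(=O)C#CC
F2 | step 5 | (R)-16-hydroxynonadec-17-yn-2-one | CC(=O)CCCCCCCCCCCCC[C@@H](O)C#CC
F3 | step 5 | (R)-18-oxononadec-2-yn-4-yl methanesulfonate | CC(=O)CCCCCCCCCCCCC[C@@H](OS(C)(=O)=O)C#CC
F4 | step 6 | (S)-2-methyl-18-oxononadeca-2,3-dienoic acid (axial chirality) | CC(=O)CCCCCCCCCCCCCC=[C@@]=C(C)C(=O)O
F5 | step 7 | 4-methoxybenzyl (S)-4-methyl-5-oxo-2-(14-oxopentadecyl)-2,5-dihydrofuran-3-carboxylate | CC(=O)CCCCCCCCCCCCC[C@@H]1OC(=O)C(C)=C1C(=O)OCc1ccc(OC)cc1
A1 | direct plan | (S)-18-methylnonadec-18-en-2-yn-4-ol | CC#C[C@@H](O)CCCCCCCCCCCCCC(C)=C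
A2 | direct plan | (S)-3-methyl-5-(14-methylpentadec-14-en-1-yl)-4-vinylfuran-2(5H)-one | C=CC1=C(C)C(=O)O[C@H]1CCCCCCCCCCCCCC(C)=C
A3 | direct plan | (S)-4-methyl-5-oxo-2-(14-oxopentadecyl)-2,5-dihydrofuran-3-carbaldehyde | CC(=O)CCCCCCCCCCCCC[C@@H]1OC(=O)C(C)=C1C=O
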